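**Assumption:** the SMILES contains no stereocentre and no stereogenic double bond. The target is therefore achiral, is drawn as one of its fast-interconverting enol tautomers, and needs no enantiocontrol.

## Retrosynthetic overview
1. Cut the aryl C5–CH2 bond of target 8. This gives aspidinol 3, which has only one free ring C–H, and the exo-methylidene enetrione 7.
2. Enetrione 7 traces back to the C6-methyl triketone 5, so the bridge carbon is the methyl group of 5 (new cross-dehydrogenative coupling).
3. Aspidinol 3 comes from para-selective O-methylation of 2, and 2 from Friedel–Crafts butanoylation of 2-methylphloroglucinol 1.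
4. Triketone 5 comes from dearomative triple C-methylation of phloracetophenone 4.
5. No ring is built. Both carbocycles come from commercial phloroglucinols, and the filicinic ring is dearomatised (step 3) before the two rings are joined (step 4).

## Route

**Step 1**
Reactants: 1 2-methylphloroglucinol
Product: 2 1-(2,4,6-trihydroxy-3-methylphenyl)butan-1-one
Conditions: PrCOCl (1.05 equiv), AlCl3 (3.5 equiv), CH2Cl2/MeNO2 1:1, 0 to 40 °C; ice/1 M HCl work-up
Reagents that add atoms: butanoyl chloride, CCCC(=O)Cl
Why: Friedel–Crafts acylation, in which the two free ring carbons of 1 are equivalent so only one mono-ketone can form, the chelated aryl ketone is deactivated towards a second acylation, and no stereocentre is formed.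

**Step 2**
Reactants: 2 1-(2,4,6-trihydroxy-3-methylphenyl)butan-1-one
Product: 3 aspidinol, 1-(2,6-dihydroxy-4-methoxy-3-methylphenyl)butan-1-one
Conditions: Me2SO4 (1.0 equiv), K2CO3 (1.0 equiv), acetone, rt, 12 h
Reagents that add atoms: dimethyl sulfate, COS(=O)(=O)OC
Why: Williamson-type O-methylation under weak base, in which the 4-OH para to the ketone is the most acidic hydroxyl and the only one that cannot hydrogen-bond to the butanoyl C=O, so one equivalent of the hard electrophile methylates it in preference to the two chelated ortho hydroxyls, and no stereocentre is formed.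

**Step 3**
Reactants: 4 2',4',6'-trihydroxyacetophenone (phloracetophenone)
Product: 5 2-acetyl-3,5-dihydroxy-4,4,6-trimethylcyclohexa-2,5-dien-1-one
Conditions: NaOMe (3.2 equiv), MeI (3.1 equiv), MeOH, 0 to 40 °C; 1 M HCl work-up, chromatography
Reagents that add atoms: iodomethane, CI
Why: Dearomative C-alkylation of a phloroglucinol anion with the soft electrophile MeI, in which carbon methylation occurs only at C3/C5 and every way of placing three methyl groups there (2 + 1) gives the same compound, so only the degree of methylation must be controlled by stoichiometry, and 5 is fully enolised with no stereocentre.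

**Step 4**
Reactants: 3 aspidinol (1.3 equiv); 5 2-acetyl-3,5-dihydroxy-4,4,6-trimethylcyclohexa-2,5-dien-1-one (1.3 equiv)
Product: 8 para-aspidin AB (target CNP0414731.0), via alkoxyamine adduct 6 (not isolated), via methylidene enetrione 7 (not isolated)
Conditions: 4-acetamido-TEMPO+ BF4− (1.0 equiv, limiting, in MeCN by syringe pump over 2 h), CH2Cl2/HFIP 4:1, 0.05 M, N2, 0 °C to rt; water wash, crystallisation from MeOH
Reagents that add atoms: none
Why: Proposed new method: an oxoammonium-triggered cross-dehydrogenative coupling of an enolic C–CH3 group with an arene C–H, in which the methyl carbon of 5 becomes the methylene bridge; C6 of 5 is a fully enolised carbon whose attack costs no aromaticity, so it outcompetes the acyl-deactivated phenol 3 for the N=O+ oxygen and gives the quaternary, transiently racemic alkoxyamine 6; 6 has no α-H for the usual collapse to a ketone and so loses the hydroxylamine by cleavage of its weak C–O bond with β-H transfer from the methyl group, the same event that ends nitroxide-mediated methacrylate polymerisation as an exo-methylene chain end, and a direct ene-type hydride transfer from the allylic CH3 would lead to the same 7; 7 is formed at low stationary concentration and is activated by hydrogen bonding from HFIP and the hydroxylammonium salt, and C5 of 3 (ortho to OH and OMe, para to OH, meta to the acyl group) then adds to its exocyclic CH2 in a Friedel–Crafts/Michael sense with re-aromatisation and re-enolisation making the step effectively irreversible, whereas the quaternary adducts of 7 with 5 and the hetero-Diels–Alder dimers of 7 are reversible reservoirs; over-oxidation of 8 is held back by the bulk of the tetramethylpiperidine oxidant against the 2,6-disubstituted benzyl group on C6 of 8, by the oxidant being the limiting and slowly dosed reagent, and by the near-neutral medium that prevents comproportionation to radical oxidants; the closest known reaction types are oxoammonium oxidation of 1,3-diketone enols, Ag2O/TEMPO generation of such enetriones for hetero-Diels–Alder trapping, oxoammonium-mediated dehydrogenative coupling next to heteroatoms, and Michael addition of acylphloroglucinols to alkylidene β-triketones; no stereocentre remains in 8.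

## Compound list
1 | 2-methylphloroglucinol (2-methylbenzene-1,3,5-triol) | Cc1c(O)cc(O)cc1O | starting material
2 | 1-(2,4,6-trihydroxy-3-methylphenyl)butan-1-one | CCCC(=O)c1c(O)c(C)c(O)cc1O | intermediate
3 | aspidinol, 1-(2,6-dihydroxy-4-methoxy-3-methylphenyl)butan-1-one | CCCC(=O)c1c(O)c(C)c(OC)cc1O | intermediate
4 | 2',4',6'-trihydroxyacetophenone (phloracetophenone) | CC(=O)c1c(O)cc(O)cc1O | starting material
5 | 2-acetyl-3,5-dihydroxy-4,4,6-trimethylcyclohexa-2,5-dien-1-one | CC(=O)C1=C(O)C(C)(C)C(O)=C(C)C1=O | intermediate
6 | 2-acetyl-6-[(4-acetamido-2,2,6,6-tetramethylpiperidin-1-yl)oxy]-3-hydroxy-4,4,6-trimethylcyclohex-2-ene-1,5-dione (racemic, transient) | CC(=O)NC1CC(C)(C)N(OC2(C)C(=O)C(C(C)=O)=C(O)C(C)(C)C2=O)C(C)(C)C1 | intermediate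
7 | 2-acetyl-3-hydroxy-4,4-dimethyl-6-methylidenecyclohex-2-ene-1,5-dione | CC(=O)C1=C(O)C(C)(C)C(=O)C(=C)C1=O | intermediate
8 | para-aspidin AB, 2-acetyl-6-[(3-butanoyl-2,4-dihydroxy-6-methoxy-5-methylphenyl)methyl]-3,5-dihydroxy-4,4-dimethylcyclohexa-2,5-dien-1-one (achiral) | CCCC(=O)c1c(O)c(C)c(OC)c(CC2=C(O)C(C)(C)C(O)=C(C(C)=O)C2=O)c1O | target

## Summary
Total step count: 4.
Longest linear sequence: 3 steps (1 → 2 → 3 → 8). The side branch 4 → 5 is 1 step.

## Three steps most likely to fail

**Step 4 (proposed new step).**
- Risks:
  - The filicinic ring of 8 can be oxidised further.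
  - The phenol 3 can be oxidised competitively.
  - Enetrione 7 can be lost to self-trapping.
- Fallback with known chemistry: it sets out from 3, with 4 supplying the partner, and comes back to the route at 8.
- Aspidinol 3 is aminomethylated at its only free ring carbon with aqueous formaldehyde and dimethylamine in ethanol at rt (Mannich reaction). This gives 1-{3-[(dimethylamino)methyl]-2,6-dihydroxy-4-methoxy-5-methylphenyl}butan-1-one F1.
- Separately, 4 is C-methylated with only two equivalents of MeI and NaOMe in MeOH. This gives acetylfilicinic acid, 2-acetyl-3,5-dihydroxy-4,4-dimethylcyclohexa-2,5-dien-1-one F2.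
- Heating F1 with F2 in dioxane at 100 °C expels the amine and gives the ortho-quinone methide 2-butanoyl-3-hydroxy-5-methoxy-4-methyl-6-methylidenecyclohexa-2,4-dien-1-one F3.
- The free C6 of F2 captures F3 by Michael addition to give 8. Each half plays only one role, which suppresses homodimers.

**Step 3.**
- Risk: di-, tri- and tetramethylated products form as a statistical mixture that is hard to separate.
- Fallback: it sets out from 1 and comes back at 5.
- Compound 1 already carries one of the three methyl groups. It is acetylated (AcCl, AlCl3, CH2Cl2/MeNO2) to 1-(2,4,6-trihydroxy-3-methylphenyl)ethan-1-one F4.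
- F4 needs only two C-methylations (MeI 2.0 equiv, NaOMe, MeOH).
- Methylation at the methyl-bearing carbon first and methylation at the free carbon first both lead to 5. The product distribution is therefore narrower.

**Step 2.**
- Risk: methylation of an ortho hydroxyl, or double methylation, because the 4-OH is flanked by the ring methyl group.
- Fallback: it sets out from 2 and comes back at 3.
- Selectivity is moved from alkylation to cleavage. Compound 2 is exhaustively methylated (excess Me2SO4, K2CO3, acetone, reflux) to 1-(2,4,6-trimethoxy-3-methylphenyl)butan-1-one F5.
- The two methoxy groups ortho to the ketone are then removed by carbonyl-chelation-directed ether cleavage (AlCl3, 5 equiv, CH2Cl2, reflux).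
- The para methoxy group cannot chelate and stays, which gives 3.

## Further compounds
F1 | step 4 | 1-{3-[(dimethylamino)methyl]-2,6-dihydroxy-4-methoxy-5-methylphenyl}butan-1-one | CCCC(=O)c1c(O)c(C)c(OC)c(CN(C)C)c1O
F2 | step 4 | acetylfilicinic acid, 2-acetyl-3,5-dihydroxy-4,4-dimethylcyclohexa-2,5-dien-1-one | CC(=O)C1=C(O)C(C)(C)C(O)=CC1=O
F3 | step 4 | 2-butanoyl-3-hydroxy-5-methoxy-4-methyl-6-methylidenecyclohexa-2,4-dien-1-one | CCCC(=O)C1=C(O)C(C)=C(OC)C(=C)C1=O
F4 | step 3 | 1-(2,4,6-trihydroxy-3-methylphenyl)ethan-1-one | CC(=O)c1c(O)c(C)c(O)cc1O
F5 | step 2 | 1-(2,4,6-trimethoxy-3-methylphenyl)butan-1-one | CCCC(=O)c1c(OC)c(C)c(OC)cc1OC
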